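Friday's run has the same loading of initiator as this flask, but more free monomer. At 12.0 h, the logarithm of its remaining free monomer reads 3.25 times Thursday's, near the 3.89 given by free monomer squared times loading. The working assumption is therefore that each step needs two molecules to meet (second-order), so at one loading the flask repeats Friday's curve, stretched in time.

| flask | free monomer | initiator | remark | time |
|---|---|---|---|---|
| Friday's | 2.2 M | 0.35 mol% | run made earlier |  |
| Thursday's | 1.6 M | 0.17 mol% | run made earlier |  |
| flask | 1.6 M | 0.35 mol% |  | 2.5 d |

| run | time / h | monomer in chains / % | free monomer / % |
|---|---|---|---|
| Friday's | 5.00 | 12 | 90 |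
| Friday's | 12.0 | 35 | 66 |
| Friday's | 25.0 | 74 | 24 |
| Friday's | 40.0 | 93 | 8 |
| Thursday's | 5.00 | 1 | 97 |
| Thursday's | 12.0 | 11 | 88 |
| Thursday's | 25.0 | 34 | 66 |
| Thursday's | 40.0 | 56 | 41 |

(readings scatter by 1.5 percentage points)

- average number of monomer units in a chain (chains begun, living or dead) at 2.5 d
- part of the free monomer that has reacted at 2.5 d

- the average divides the monomer in chains by the number of chains begun, living and dead together
- what was read earlier has a scatter of 1.5 percentage points, one standard deviation
- the earlier runs do not show the number of chains; that part of a forecast is a guess

The flask holds free monomer, initiator and growing chains. Its 2.5 d equals 43.6 h on Friday's clock, the time scaled by the flask's charge over Friday's. Friday's late fall, carried past its last reading, leaves 6.13% free monomer. The runs show no chains; one chain per initiator molecule gives 268 units, and fewer chains give more. Do not add free monomer or initiator on its own to this flask, since either changes the loading and the clock is reckoned at Friday's loading.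

The forecast gives 94% and 285, above that 268, and adds “Incomplete initiation would raise it”. The flask gives 94.8% and 442.

    free monomer + initiator → living end + monomer in chains (k = 3.83 × 10⁻⁴ L mol⁻¹ min⁻¹)
    free monomer + living end → monomer in chains + living end, rate k2*[living end]*[free monomer] (k = 0.315 L mol⁻¹ min⁻¹)
    2 free monomer → homo dimer (k = 4.10 × 10⁻⁶ L mol⁻¹ min⁻¹)

The flask keeps 5.15% free monomer against the 6.13% reckoned, with 39% of its initiator unused. The same clock serves a neighbour, this flask read at 15 h, which is 10.9 h on Friday's clock. A straight line between Friday's readings at 5.00 h and 12.0 h gives 69.7% free monomer there. The neighbour holds 69.7% free monomer, and its chains average 218 units.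

The readings are calculated with constants of no real substance; scatter was added.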